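**Plan**
- Retrosynthesis: the acetate and both acids are unmasked last. C8=C17 is cut (Wittig) back to a C8 ketone, then C12–C13 (B-alkyl Suzuki coupling) and C11=C12 (Wittig) back to a C9 formyl group.
- Ring B holds the quaternary C10 (methyl C20) beside C9 (which carries C11) and the methylene-bearing, hence oxygenatable, C8. It is therefore cut at C5–C10 and C8–C9 into a C5=C6–C7=C8–OSi diene and a C9=C10 (E)-enal, with C1–C4 of ring A as the connecting chain.
- Forward: the acyclic chain is joined in the order C1–C2 (keto ester dianion), C4–C5 and C4–C18 (two enolate alkylations), C6=C7 (cross-metathesis). One intramolecular Diels–Alder reaction then closes ring B and, as the tether ring, ring A; the side chain and the exocyclic methylene follow.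
- Stereochemistry: C3 from a Noyori hydrogenation; C4 from two Fráter–Seebach alkylations (allyl first, methyl second, each anti to the C3 oxygen); C5, C9 and C10 from the endo, chair-tether cycloaddition relayed from C3/C4; 13E from stereoretentive coupling of an (E)-enol triflate.

Key step: step 13

Remark: soft enolisation in step 10 is assumed to give mainly the (1E,3E) dienol ether; a (1Z) isomer cannot reach the reactive s-cis geometry and should be left behind in step 13.
Naming: bicyclic compounds are named on the labdane skeleton with labdane numbering; β is the face of the C20 methyl group.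

**Route**

Step 1
Reactants: 1 3-methylbut-2-en-1-ol (prenol)
Product: 2 3-methylbut-2-en-1-yl pivalate
Conditions: t-BuCOCl, pyridine, DMAP (cat.), CH2Cl2, 0 °C → rt
Reagents that add atoms: pivaloyl chloride, CC(C)(C)C(=O)Cl
Why: DMAP-catalysed O-acylation of a primary alcohol; the pivalate has no α-hydrogen and a shielded carbonyl group, so it should pass the later lithium amide steps and still be removable by hydride.

Step 2
Reactants: 2 3-methylbut-2-en-1-yl pivalate
Product: 3 (2E)-4-hydroxy-3-methylbut-2-en-1-yl pivalate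
Conditions: SeO2 (cat.), t-BuOOH, CH2Cl2, rt
Reagents that add atoms: tert-butyl hydroperoxide, CC(C)(C)OO; selenium dioxide (catalytic oxygen carrier), O=[Se]=O
Why: Riley allylic oxidation (ene reaction then [2,3]-sigmatropic shift) attacks the methyl group trans to the chain of a trisubstituted alkene, so the E-hydroxymethyl isomer should be formed, as is usual for prenyl esters.

Step 3
Reactants: 3 (2E)-4-hydroxy-3-methylbut-2-en-1-yl pivalate
Product: 4 (2E)-4-bromo-3-methylbut-2-en-1-yl pivalate
Conditions: CBr4, PPh3, CH2Cl2, 0 °C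
Reagents that add atoms: tetrabromomethane, BrC(Br)(Br)Br
Why: Appel bromination displaces the alkoxyphosphonium ion at the primary carbon by SN2 attack, which should leave the double-bond position and geometry untouched.

Step 4
Reactants: 5 tert-butyl acetoacetate; 4 (2E)-4-bromo-3-methylbut-2-en-1-yl pivalate
Product: 7 tert-butyl (6E)-6-methyl-3-oxo-8-(pivaloyloxy)oct-6-enoate, via acetoacetate dianion 6 (not isolated)
Conditions: NaH, THF, 0 °C; n-BuLi, 0 °C; then 4, 0 °C → rt; 1 M HCl
Reagents that add atoms: none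
Why: acetoacetate dianion alkylation takes place at the more basic terminal carbon (C2 of the target), and the primary allylic bromide should react by direct SN2 substitution far faster than the hindered pivalate is attacked.

Step 5
Reactants: 7 tert-butyl (6E)-6-methyl-3-oxo-8-(pivaloyloxy)oct-6-enoate
Product: 8 tert-butyl (3S,6E)-3-hydroxy-6-methyl-8-(pivaloyloxy)oct-6-enoate
Conditions: H2 (10 bar), RuCl2[(S)-BINAP] (cat.), MeOH, 50 °C
Reagents that add atoms: none
Why: Noyori asymmetric hydrogenation of a β-keto ester, in which the chelated (S)-BINAP ruthenium dichloride catalyst should deliver hydrogen to one carbonyl face and set C3 as S, while the non-coordinating trisubstituted alkene is not a substrate for this catalyst.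

Step 6
Reactants: 8 tert-butyl (3S,6E)-3-hydroxy-6-methyl-8-(pivaloyloxy)oct-6-enoate; 9 allyl bromide
Product: 11 tert-butyl (2S,3S,6E)-3-hydroxy-6-methyl-8-(pivaloyloxy)-2-(prop-2-en-1-yl)oct-6-enoate, via dilithium alkoxide enolate 10 (not isolated)
Conditions: LiN(i-Pr)2 (2.2 equiv), THF, −78 → −20 °C; 9, DMPU, −78 → −20 °C; then H2O
Reagents that add atoms: none
Why: Fráter–Seebach alkylation, in which the chelated dilithium alkoxide enolate is allylated on the face anti to the C3 oxygen (2S); this centre is made planar again in step 7, so clean C-alkylation is what matters here.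

Step 7
Reactants: 11 tert-butyl (2S,3S,6E)-3-hydroxy-6-methyl-8-(pivaloyloxy)-2-(prop-2-en-1-yl)oct-6-enoate
Product: 13 tert-butyl (2R,3S,6E)-3-hydroxy-2,6-dimethyl-8-(pivaloyloxy)-2-(prop-2-en-1-yl)oct-6-enoate, via dilithium alkoxide enolate 12 (not isolated)
Conditions: LiN(i-Pr)2 (2.5 equiv), THF/DMPU, −78 → −10 °C; MeI, −78 → 0 °C; then H2O
Reagents that add atoms: iodomethane, CI
Why: a second Fráter–Seebach alkylation, in which iodomethane again enters anti to the C3 oxygen of the chelated tetrasubstituted enolate, so that the methyl group (C18) ends anti and the allyl group syn to oxygen, which is the C3/C4 relationship of the target (quaternary C4 set as 2R).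

Step 8
Reactants: 13 tert-butyl (2R,3S,6E)-3-hydroxy-2,6-dimethyl-8-(pivaloyloxy)-2-(prop-2-en-1-yl)oct-6-enoate
Product: 14 tert-butyl (2R,3S,6E)-3-(tert-butyldimethylsilyloxy)-2,6-dimethyl-8-(pivaloyloxy)-2-(prop-2-en-1-yl)oct-6-enoate
Conditions: t-BuMe2SiOTf, 2,6-lutidine, CH2Cl2, −78 → 0 °C
Reagents that add atoms: tert-butyldimethylsilyl triflate, CC(C)(C)[Si](C)(C)OS(=O)(=O)C(F)(F)F
Why: silylation with a silyl triflate and 2,6-lutidine is the standard way to protect a hindered secondary alcohol, and the short reaction at low temperature should spare the tert-butyl ester.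

Step 9
Reactants: 14 tert-butyl (2R,3S,6E)-3-(tert-butyldimethylsilyloxy)-2,6-dimethyl-8-(pivaloyloxy)-2-(prop-2-en-1-yl)oct-6-enoate; 15 (E)-but-2-enal (crotonaldehyde)
Product: 16 tert-butyl (2R,3S,6E)-3-(tert-butyldimethylsilyloxy)-2,6-dimethyl-2-[(2E)-4-oxobut-2-en-1-yl]-8-(pivaloyloxy)oct-6-enoate
Conditions: 15 (excess), second-generation Hoveyda–Grubbs catalyst (cat.), CH2Cl2, 40 °C
Reagents that add atoms: none
Why: olefin cross-metathesis of a terminal alkene with excess crotonaldehyde should give the E-enal with loss of propene, the trisubstituted alkene being inert to the catalyst.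

Step 10
Reactants: 16 tert-butyl (2R,3S,6E)-3-(tert-butyldimethylsilyloxy)-2,6-dimethyl-2-[(2E)-4-oxobut-2-en-1-yl]-8-(pivaloyloxy)oct-6-enoate
Product: 17 tert-butyl (2R,3S,6E)-3-(tert-butyldimethylsilyloxy)-2,6-dimethyl-8-(pivaloyloxy)-2-[(1E,3E)-4-(triethylsilyloxy)buta-1,3-dien-1-yl]oct-6-enoate
Conditions: Et3SiOTf, Et3N, Et2O, −78 → 0 °C
Reagents that add atoms: triethylsilyl triflate, CC[Si](CC)(CC)OS(=O)(=O)C(F)(F)F
Why: soft enolisation (O-silylation of the enal, then γ-deprotonation at C5 by the amine) gives the 1-silyloxy diene; the s-trans enal should give the E enol ether and the quaternary C4 should take the trans position on the new C5=C6 bond.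

Step 11
Reactants: 17 tert-butyl (2R,3S,6E)-3-(tert-butyldimethylsilyloxy)-2,6-dimethyl-8-(pivaloyloxy)-2-[(1E,3E)-4-(triethylsilyloxy)buta-1,3-dien-1-yl]oct-6-enoate
Product: 18 tert-butyl (2R,3S,6E)-3-(tert-butyldimethylsilyloxy)-8-hydroxy-2,6-dimethyl-2-[(1E,3E)-4-(triethylsilyloxy)buta-1,3-dien-1-yl]oct-6-enoate
Conditions: i-Bu2AlH, CH2Cl2, −78 °C; aq. potassium sodium tartrate
Reagents that add atoms: none
Why: reductive ester cleavage with i-Bu2AlH should remove the unhindered primary pivalate at −78 °C, whereas the tert-butyl ester on a quaternary carbon is too shielded to react and silyl enol ethers are inert to the hydride; the neutral tartrate work-up keeps the dienol ether intact.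

Step 12
Reactants: 18 tert-butyl (2R,3S,6E)-3-(tert-butyldimethylsilyloxy)-8-hydroxy-2,6-dimethyl-2-[(1E,3E)-4-(triethylsilyloxy)buta-1,3-dien-1-yl]oct-6-enoate
Product: 19 tert-butyl (2R,3S,6E)-3-(tert-butyldimethylsilyloxy)-2,6-dimethyl-8-oxo-2-[(1E,3E)-4-(triethylsilyloxy)buta-1,3-dien-1-yl]oct-6-enoate
Conditions: MnO2, CH2Cl2, rt
Reagents that add atoms: none
Why: MnO2 oxidises allylic alcohols selectively under neutral heterogeneous conditions, which should leave the silyl dienol ether and the E geometry of the new enal untouched.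

Step 13
Reactants: 19 tert-butyl (2R,3S,6E)-3-(tert-butyldimethylsilyloxy)-2,6-dimethyl-8-oxo-2-[(1E,3E)-4-(triethylsilyloxy)buta-1,3-dien-1-yl]oct-6-enoate
Product: 20 tert-butyl 3β-(tert-butyldimethylsilyloxy)-11-oxo-8β-(triethylsilyloxy)-12,13,14,15,16,17-hexanorlabd-6-en-19-oate (trans-fused octalin; C9 formyl equatorial; C8 silyloxy axial)
Conditions: toluene (0.01 M), BHT (cat.), 130 °C, sealed tube
Reagents that add atoms: none
Why: The step is a thermal, concerted but asynchronous, normal-demand [4+2] cycloaddition between the 1-silyloxy diene C5=C6–C7=C8 (largest HOMO coefficient at C5) and the enal C9=C10 (largest LUMO coefficient at the β-carbon C10), so the leading C5–C10 bond is the electronically matched one; the closest known reaction type is the intramolecular Diels–Alder reaction of terminally activated (E)-1,7,9-decatrienals to trans-fused octalins. Ring B closes as the six-membered cycloadduct ring through both new bonds (C5–C10 and C8–C9), and ring A closes at the same time as the six-membered ring spanned by the four-carbon tether C1–C4. Suprafacial addition to the E dienophile keeps the formyl group and the C20 methyl cis (C9 relative to C10), the endo placement of the formyl group under the diene with the tether anti makes H5 trans to the C20 methyl (C5 relative to C10, trans ring fusion), and the same endo mode with the E enol ether places the C8 silyloxy group cis to the formyl group. The diene face is chosen by the C3 and C4 centres through a chair-like tether with the C3 silyloxy group and the C18 methyl equatorial and the ester axial, because the other chair would force a 1,3-diaxial methyl/methyl contact (C18/C20) and an axial silyloxy group. The step needs endo over exo selectivity, one π-face over the other and bond formation at the fully substituted C10; the electron-rich silyloxy diene, the unhindered formyl activator and the E,E diene geometry from step 10 are what the substrate brings to this.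

Step 14
Reactants: 20 tert-butyl 3β-(tert-butyldimethylsilyloxy)-11-oxo-8β-(triethylsilyloxy)-12,13,14,15,16,17-hexanorlabd-6-en-19-oate
Product: 21 tert-butyl 3β-(tert-butyldimethylsilyloxy)-11-oxo-8β-(triethylsilyloxy)-12,13,14,15,16,17-hexanorlabdan-19-oate
Conditions: H2 (1 atm), Pd/C, EtOAc, rt
Reagents that add atoms: none
Why: heterogeneous catalytic hydrogenation should saturate the cis-disubstituted C6=C7 bond while the aldehyde, the silyl ethers and the ester stay intact; no stereocentre is formed.

Step 15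
Reactants: 21 tert-butyl 3β-(tert-butyldimethylsilyloxy)-11-oxo-8β-(triethylsilyloxy)-12,13,14,15,16,17-hexanorlabdan-19-oate
Product: 22 tert-butyl 3β-(tert-butyldimethylsilyloxy)-8β-(triethylsilyloxy)-13,14,15,16,17-pentanorlabd-11-en-19-oate
Conditions: Ph3PCH3Br, KN(SiMe3)2, THF, 0 °C; then 21, −78 → 0 °C
Reagents that add atoms: methyltriphenylphosphonium bromide, C[P+](c1ccccc1)(c1ccccc1)c1ccccc1.[Br-]
Why: Wittig methylenation; the unstabilised ylide should add to the aldehyde at low temperature faster than it deprotonates C9, so that the β-silyloxy aldehyde is converted without elimination or epimerisation.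

Step 16
Reactants: 5 tert-butyl acetoacetate
Product: 23 tert-butyl (2E)-3-(trifluoromethylsulfonyloxy)but-2-enoate
Conditions: Tf2O, aq. Me4NOH, hexanes, 5 °C
Reagents that add atoms: trifluoromethanesulfonic anhydride, O=S(=O)(OS(=O)(=O)C(F)(F)F)C(F)(F)F
Why: O-sulfonylation of the acetoacetate enolate; with the non-coordinating tetramethylammonium counter-ion the enolate should adopt the extended, non-chelated form, which gives the E enol triflate (triflate trans to the ester).

Step 17
Reactants: 22 tert-butyl 3β-(tert-butyldimethylsilyloxy)-8β-(triethylsilyloxy)-13,14,15,16,17-pentanorlabd-11-en-19-oate; 23 tert-butyl (2E)-3-(trifluoromethylsulfonyloxy)but-2-enoate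
Product: 25 di-tert-butyl 3β-(tert-butyldimethylsilyloxy)-8β-(triethylsilyloxy)-17-norlabd-13E-ene-15,19-dioate, via B-alkyl-9-borabicyclononane 24 (not isolated)
Conditions: 9-BBN, THF, 0 °C → rt; then 23, PdCl2(dppf) (cat.), aq. K3PO4, THF/DMF, 50 °C
Reagents that add atoms: none
Why: anti-Markovnikov hydroboration of the monosubstituted alkene puts boron on C12, and the B-alkyl Suzuki–Miyaura coupling should proceed with retention of the enol triflate geometry, which fixes the 13E double bond.

Step 18
Reactants: 25 di-tert-butyl 3β-(tert-butyldimethylsilyloxy)-8β-(triethylsilyloxy)-17-norlabd-13E-ene-15,19-dioate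
Product: 26 di-tert-butyl 3β-(tert-butyldimethylsilyloxy)-8β-hydroxy-17-norlabd-13E-ene-15,19-dioate
Conditions: PPTS (cat.), MeOH/CH2Cl2, 0 °C → rt
Reagents that add atoms: none
Why: acid-catalysed methanolysis should cleave the triethylsilyl ether much faster than the tert-butyldimethylsilyl ether, and tert-butyl esters are inert to the weak acid.

Step 19
Reactants: 26 di-tert-butyl 3β-(tert-butyldimethylsilyloxy)-8β-hydroxy-17-norlabd-13E-ene-15,19-dioate
Product: 27 di-tert-butyl 3β-(tert-butyldimethylsilyloxy)-8-oxo-17-norlabd-13E-ene-15,19-dioate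
Conditions: Dess–Martin periodinane, CH2Cl2, rt
Reagents that add atoms: none
Why: Dess–Martin oxidation of the axial secondary alcohol under near-neutral conditions; C9 keeps its equatorial side chain, which is also the more stable arrangement next to the ketone.

Step 20
Reactants: 27 di-tert-butyl 3β-(tert-butyldimethylsilyloxy)-8-oxo-17-norlabd-13E-ene-15,19-dioate
Product: 28 di-tert-butyl 3β-(tert-butyldimethylsilyloxy)labda-8(17),13E-diene-15,19-dioate
Conditions: Ph3PCH3Br (in excess over base), KOt-Bu, toluene, rt → 50 °C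
Reagents that add atoms: methyltriphenylphosphonium bromide, C[P+](c1ccccc1)(c1ccccc1)c1ccccc1.[Br-]
Why: Wittig methylenation of the ketone; keeping the phosphonium salt in excess leaves no free alkoxide to deprotonate the γ-positions of the enoate, so the 13E geometry and the C9 configuration should be retained.

Step 21
Reactants: 28 di-tert-butyl 3β-(tert-butyldimethylsilyloxy)labda-8(17),13E-diene-15,19-dioate
Product: 29 di-tert-butyl 3β-hydroxylabda-8(17),13E-diene-15,19-dioate
Conditions: HF·pyridine, pyridine, THF, 0 → 40 °C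
Reagents that add atoms: none
Why: fluoride-mediated desilylation with buffered HF·pyridine is non-basic and only weakly acidic, so the enoate geometry, the exocyclic alkene and the tert-butyl esters should be unaffected.

Step 22
Reactants: 29 di-tert-butyl 3β-hydroxylabda-8(17),13E-diene-15,19-dioate
Product: 30 di-tert-butyl 3β-acetoxylabda-8(17),13E-diene-15,19-dioate
Conditions: Ac2O, pyridine, DMAP (cat.), CH2Cl2, rt
Reagents that add atoms: acetic anhydride, CC(=O)OC(C)=O
Why: DMAP-catalysed acetylation of the equatorial 3β-hydroxyl group, which is the only nucleophilic site left.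

Step 23
Reactants: 30 di-tert-butyl 3β-acetoxylabda-8(17),13E-diene-15,19-dioate
Product: 32 3β-acetoxyagathic acid (3β-acetoxylabda-8(17),13E-diene-15,19-dioic acid), via bis(trimethylsilyl) ester 31 (not isolated)
Conditions: Me3SiOTf, 2,6-lutidine, CH2Cl2, 0 °C → rt; then H2O (pH 5 buffer)
Reagents that add atoms: none
Why: silyl-triflate-mediated tert-butyl ester cleavage, in which O-silylation of each ester carbonyl is followed by loss of the tert-butyl cation as isobutene (alkyl–oxygen cleavage, so the shielding of the axial C19 carbonyl carbon does not matter); the lutidine buffer should keep the exocyclic alkene from migrating, and the silyl esters hydrolyse on aqueous work-up while the acetate stays.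

**Compound list**
1 | 3-methylbut-2-en-1-ol (prenol) | CC(C)=CCO | starting material
2 | 3-methylbut-2-en-1-yl pivalate | CC(C)=CCOC(=O)C(C)(C)C | intermediate
3 | (2E)-4-hydroxy-3-methylbut-2-en-1-yl pivalate | OC/C(C)=C/COC(=O)C(C)(C)C | intermediate
4 | (2E)-4-bromo-3-methylbut-2-en-1-yl pivalate | BrC/C(C)=C/COC(=O)C(C)(C)C | intermediate
5 | tert-butyl acetoacetate | CC(=O)CC(=O)OC(C)(C)C | starting material
6 | sodium lithium dianion of tert-butyl acetoacetate (not isolated) | [Na+].[Li+].[CH2-]C(=O)[CH-]C(=O)OC(C)(C)C | intermediate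
7 | tert-butyl (6E)-6-methyl-3-oxo-8-(pivaloyloxy)oct-6-enoate | CC(C)(C)OC(=O)CC(=O)CC/C(C)=C/COC(=O)C(C)(C)C | intermediate
8 | tert-butyl (3S,6E)-3-hydroxy-6-methyl-8-(pivaloyloxy)oct-6-enoate | CC(C)(C)OC(=O)C[C@@H](O)CC/C(C)=C/COC(=O)C(C)(C)C | intermediate
9 | allyl bromide | C=CCBr | starting material
10 | dilithium alkoxide enolate of 8 (not isolated) | [Li+].[Li+].[O-]C(=C[C@@H]([O-])CC/C(C)=C/COC(=O)C(C)(C)C)OC(C)(C)C | intermediate
11 | tert-butyl (2S,3S,6E)-3-hydroxy-6-methyl-8-(pivaloyloxy)-2-(prop-2-en-1-yl)oct-6-enoate | CC(C)(C)OC(=O)[C@@H](CC=C)[C@@H](O)CC/C(C)=C/COC(=O)C(C)(C)C | intermediate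
12 | dilithium alkoxide enolate of 11 (not isolated) | [Li+].[Li+].[O-]C(=C(CC=C)[C@@H]([O-])CC/C(C)=C/COC(=O)C(C)(C)C)OC(C)(C)C | intermediate
13 | tert-butyl (2R,3S,6E)-3-hydroxy-2,6-dimethyl-8-(pivaloyloxy)-2-(prop-2-en-1-yl)oct-6-enoate | CC(C)(C)OC(=O)[C@@](CC=C)(C)[C@@H](O)CC/C(C)=C/COC(=O)C(C)(C)C | intermediate
14 | tert-butyl (2R,3S,6E)-3-(tert-butyldimethylsilyloxy)-2,6-dimethyl-8-(pivaloyloxy)-2-(prop-2-en-1-yl)oct-6-enoate | CC(C)(C)OC(=O)[C@@](CC=C)(C)[C@@H](O[Si](C)(C)C(C)(C)C)CC/C(C)=C/COC(=O)C(C)(C)C | intermediate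
15 | (E)-but-2-enal (crotonaldehyde) | C/C=C/C=O | starting material
16 | tert-butyl (2R,3S,6E)-3-(tert-butyldimethylsilyloxy)-2,6-dimethyl-2-[(2E)-4-oxobut-2-en-1-yl]-8-(pivaloyloxy)oct-6-enoate | CC(C)(C)OC(=O)[C@@](C/C=C/C=O)(C)[C@@H](O[Si](C)(C)C(C)(C)C)CC/C(C)=C/COC(=O)C(C)(C)C | intermediate
17 | tert-butyl (2R,3S,6E)-3-(tert-butyldimethylsilyloxy)-2,6-dimethyl-8-(pivaloyloxy)-2-[(1E,3E)-4-(triethylsilyloxy)buta-1,3-dien-1-yl]oct-6-enoate | CC(C)(C)OC(=O)[C@@](/C=C/C=C/O[Si](CC)(CC)CC)(C)[C@@H](O[Si](C)(C)C(C)(C)C)CC/C(C)=C/COC(=O)C(C)(C)C | intermediate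
18 | tert-butyl (2R,3S,6E)-3-(tert-butyldimethylsilyloxy)-8-hydroxy-2,6-dimethyl-2-[(1E,3E)-4-(triethylsilyloxy)buta-1,3-dien-1-yl]oct-6-enoate | CC(C)(C)OC(=O)[C@@](/C=C/C=C/O[Si](CC)(CC)CC)(C)[C@@H](O[Si](C)(C)C(C)(C)C)CC/C(C)=C/CO | intermediate
19 | tert-butyl (2R,3S,6E)-3-(tert-butyldimethylsilyloxy)-2,6-dimethyl-8-oxo-2-[(1E,3E)-4-(triethylsilyloxy)buta-1,3-dien-1-yl]oct-6-enoate (cycloaddition precursor) | CC(C)(C)OC(=O)[C@@](/C=C/C=C/O[Si](CC)(CC)CC)(C)[C@@H](O[Si](C)(C)C(C)(C)C)CC/C(C)=C/C=O | intermediate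
20 | tert-butyl 3β-(tert-butyldimethylsilyloxy)-11-oxo-8β-(triethylsilyloxy)-12,13,14,15,16,17-hexanorlabd-6-en-19-oate (cycloadduct) | CC[Si](CC)(CC)O[C@H]1C=C[C@@H]2[C@](C)(CC[C@H](O[Si](C)(C)C(C)(C)C)[C@]2(C)C(=O)OC(C)(C)C)[C@H]1C=O | intermediate
21 | tert-butyl 3β-(tert-butyldimethylsilyloxy)-11-oxo-8β-(triethylsilyloxy)-12,13,14,15,16,17-hexanorlabdan-19-oate | CC[Si](CC)(CC)O[C@H]1CC[C@@H]2[C@](C)(CC[C@H](O[Si](C)(C)C(C)(C)C)[C@]2(C)C(=O)OC(C)(C)C)[C@H]1C=O | intermediate
22 | tert-butyl 3β-(tert-butyldimethylsilyloxy)-8β-(triethylsilyloxy)-13,14,15,16,17-pentanorlabd-11-en-19-oate | CC[Si](CC)(CC)O[C@H]1CC[C@@H]2[C@](C)(CC[C@H](O[Si](C)(C)C(C)(C)C)[C@]2(C)C(=O)OC(C)(C)C)[C@H]1C=C | intermediate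
23 | tert-butyl (2E)-3-(trifluoromethylsulfonyloxy)but-2-enoate | C/C(OS(=O)(=O)C(F)(F)F)=C\C(=O)OC(C)(C)C | intermediate
24 | tert-butyl 12-(9-borabicyclo[3.3.1]nonan-9-yl)-3β-(tert-butyldimethylsilyloxy)-8β-(triethylsilyloxy)-13,14,15,16,17-pentanorlabdan-19-oate (not isolated) | CC[Si](CC)(CC)O[C@H]1CC[C@@H]2[C@](C)(CC[C@H](O[Si](C)(C)C(C)(C)C)[C@]2(C)C(=O)OC(C)(C)C)[C@H]1CCB3C4CCCC3CCC4 | intermediate
25 | di-tert-butyl 3β-(tert-butyldimethylsilyloxy)-8β-(triethylsilyloxy)-17-norlabd-13E-ene-15,19-dioate | CC[Si](CC)(CC)O[C@H]1CC[C@@H]2[C@](C)(CC[C@H](O[Si](C)(C)C(C)(C)C)[C@]2(C)C(=O)OC(C)(C)C)[C@H]1CC/C(C)=C/C(=O)OC(C)(C)C | intermediate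
26 | di-tert-butyl 3β-(tert-butyldimethylsilyloxy)-8β-hydroxy-17-norlabd-13E-ene-15,19-dioate | O[C@H]1CC[C@@H]2[C@](C)(CC[C@H](O[Si](C)(C)C(C)(C)C)[C@]2(C)C(=O)OC(C)(C)C)[C@H]1CC/C(C)=C/C(=O)OC(C)(C)C | intermediate
27 | di-tert-butyl 3β-(tert-butyldimethylsilyloxy)-8-oxo-17-norlabd-13E-ene-15,19-dioate | O=C1CC[C@@H]2[C@](C)(CC[C@H](O[Si](C)(C)C(C)(C)C)[C@]2(C)C(=O)OC(C)(C)C)[C@H]1CC/C(C)=C/C(=O)OC(C)(C)C | intermediate
28 | di-tert-butyl 3β-(tert-butyldimethylsilyloxy)labda-8(17),13E-diene-15,19-dioate | C=C1CC[C@@H]2[C@](C)(CC[C@H](O[Si](C)(C)C(C)(C)C)[C@]2(C)C(=O)OC(C)(C)C)[C@H]1CC/C(C)=C/C(=O)OC(C)(C)C | intermediate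
29 | di-tert-butyl 3β-hydroxylabda-8(17),13E-diene-15,19-dioate | C=C1CC[C@@H]2[C@](C)(CC[C@H](O)[C@]2(C)C(=O)OC(C)(C)C)[C@H]1CC/C(C)=C/C(=O)OC(C)(C)C | intermediate
30 | di-tert-butyl 3β-acetoxylabda-8(17),13E-diene-15,19-dioate | C=C1CC[C@@H]2[C@](C)(CC[C@H](OC(C)=O)[C@]2(C)C(=O)OC(C)(C)C)[C@H]1CC/C(C)=C/C(=O)OC(C)(C)C | intermediate
31 | bis(trimethylsilyl) 3β-acetoxylabda-8(17),13E-diene-15,19-dioate (not isolated) | C=C1CC[C@@H]2[C@](C)(CC[C@H](OC(C)=O)[C@]2(C)C(=O)O[Si](C)(C)C)[C@H]1CC/C(C)=C/C(=O)O[Si](C)(C)C | intermediate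
32 | 3β-acetoxyagathic acid (3β-acetoxylabda-8(17),13E-diene-15,19-dioic acid) | C=C1CC[C@@H]2[C@](C)(CC[C@H](OC(C)=O)[C@]2(C)C(=O)O)[C@H]1CC/C(C)=C/C(=O)O | target

**Step count**
Total steps: 23. Longest linear sequence: 22 steps (steps 1–15 and 17–23, from prenol); step 16 is a one-step side branch.

**Steps most likely to fail**

Step 13. Bond formation at the fully substituted C10 may be slow, and during the long heating the silyl dienol ether may isomerise or hydrolyse, the endo preference may erode, and the β-silyloxy aldehyde adduct may lose triethylsilanol. Fallback: setting out from 19, ring B would be closed at −78 °C as a Lewis-acid-bound polar annulation instead of a thermal pericyclic reaction (Me2AlCl, CH2Cl2; C5–C10 bond formation in the manner of a vinylogous Mukaiyama–Michael addition, then collapse of C9 onto C8). The adduct would be secured at the alcohol oxidation level by adding NaBH4/MeOH before isolation, to give tert-butyl 3β-(tert-butyldimethylsilyloxy)-11-hydroxy-8β-(triethylsilyloxy)-12,13,14,15,16,17-hexanorlabd-6-en-19-oate F1. Hydrogenation (H2, Pd/C, EtOAc) would give tert-butyl 3β-(tert-butyldimethylsilyloxy)-11-hydroxy-8β-(triethylsilyloxy)-12,13,14,15,16,17-hexanorlabdan-19-oate F2, and Dess–Martin oxidation of F2 comes back to the route at 21.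

Step 7. Enolisation of the crowded α-allyl β-alkoxide ester may be incomplete, retro-aldol fragmentation may compete, or the anti selectivity of the methylation may erode. Fallback: setting out from keto ester 7, the order of events at C3/C4 would be inverted. C-Methylation (MeI, K2CO3, acetone) gives tert-butyl (6E)-2,6-dimethyl-3-oxo-8-(pivaloyloxy)oct-6-enoate F3. Palladium-catalysed asymmetric allylic alkylation (allyl acetate, [Pd(C3H5)Cl]2, the enantiomer of the 1,2-diaminocyclohexane bis(2-diphenylphosphinobenzamide) ligand that delivers 2R, base, toluene) gives tert-butyl (2R,6E)-2,6-dimethyl-3-oxo-8-(pivaloyloxy)-2-(prop-2-en-1-yl)oct-6-enoate F4. Reagent-controlled Corey–Bakshi–Shibata reduction ((R)-2-methyl-oxazaborolidine, catecholborane) of the ketone flanked by the quaternary carbon and a methylene group should give the 3S alcohol, which is 13.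

Step 23. The exocyclic 8(17) double bond may migrate into the ring under the acidic conditions, or cleavage of the shielded axial C19 ester may stay incomplete. Fallback: setting out from ketone 27, all acid-labile groups would be removed before the exocyclic alkene exists. CF3CO2H/H2O cleaves both tert-butyl esters and the silyl ether to give 3β-hydroxy-8-oxo-17-norlabd-13E-ene-15,19-dioic acid F5. Wittig methylenation with excess Ph3P=CH2 in DMSO/THF, with the carboxylates and the alkoxide as spectators, gives 3β-hydroxylabda-8(17),13E-diene-15,19-dioic acid (3β-hydroxyagathic acid) F6. Acetylation (Ac2O, pyridine, DMAP; aqueous work-up to hydrolyse mixed anhydrides) comes back to the route at the target 32.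

Further compounds
F1 | step 13 | tert-butyl 3β-(tert-butyldimethylsilyloxy)-11-hydroxy-8β-(triethylsilyloxy)-12,13,14,15,16,17-hexanorlabd-6-en-19-oate | CC[Si](CC)(CC)O[C@H]1C=C[C@@H]2[C@](C)(CC[C@H](O[Si](C)(C)C(C)(C)C)[C@]2(C)C(=O)OC(C)(C)C)[C@H]1CO
F2 | step 13 | tert-butyl 3β-(tert-butyldimethylsilyloxy)-11-hydroxy-8β-(triethylsilyloxy)-12,13,14,15,16,17-hexanorlabdan-19-oate | CC[Si](CC)(CC)O[C@H]1CC[C@@H]2[C@](C)(CC[C@H](O[Si](C)(C)C(C)(C)C)[C@]2(C)C(=O)OC(C)(C)C)[C@H]1CO
F3 | step 7 | tert-butyl (6E)-2,6-dimethyl-3-oxo-8-(pivaloyloxy)oct-6-enoate | CC(C)(C)OC(=O)C(C)C(=O)CC/C(C)=C/COC(=O)C(C)(C)C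
F4 | step 7 | tert-butyl (2R,6E)-2,6-dimethyl-3-oxo-8-(pivaloyloxy)-2-(prop-2-en-1-yl)oct-6-enoate | CC(C)(C)OC(=O)[C@@](CC=C)(C)C(=O)CC/C(C)=C/COC(=O)C(C)(C)C
F5 | step 23 | 3β-hydroxy-8-oxo-17-norlabd-13E-ene-15,19-dioic acid | O=C1CC[C@@H]2[C@](C)(CC[C@H](O)[C@]2(C)C(=O)O)[C@H]1CC/C(C)=C/C(=O)O
F6 | step 23 | 3β-hydroxylabda-8(17),13E-diene-15,19-dioic acid | C=C1CC[C@@H]2[C@](C)(CC[C@H](O)[C@]2(C)C(=O)O)[C@H]1CC/C(C)=C/C(=O)O
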